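In this closed flask, target, isomer of the product A and whatever you cannot see always add up to the whole charge. At 0.667 min the unseen part is down to 30.4%, so the first reading already lies far from the start.

- violet: starting material 0.32 M; other conformer 1 equiv; the very flask that is asked about, followed so far
- flask: starting material 0.32 M; other conformer 1.00 equiv; time 25 min

violet run (percent of the starting material and other conformer together charged)

| time / min | target / % | isomer of the product A / % |
|---|---|---|
| 0.667 | 35.1 | 34.5 |
| 1.33 | 31.0 | 49.2 |
| 2.00 | 24.9 | 56.3 |
| 2.50 | 20.6 | 58.6 |
| 3.00 | 17.2 | 60.0 |
| 4.00 | 13.1 | 61.3 |
| 5.00 | 9.7 | 62.2 |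

(readings scatter by 0.3 percentage points)

- share of target in target plus isomer of the product A at 0.20 s
- share of target in target plus isomer of the product A at 25 min
- which of target and isomer of the product A there is more of at 25 min

My reckoning carries one quantity, the early odds per equivalent: target over isomer of the product A as first formed, times the equivalents of other conformer, a selectivity factor. The time 0.20 s is far earlier than the first reading, so I read it as the start.

The odds are 1.02 at the first reading and 0.630 at the second. Going back, the factor per step grows from 1.42 to 1.61. One more step of 1.61 gives the lower bound, 1.64, a share of 62.1%. The upper bound, 2.65 or 72.6%, is my judgement, with that factor squared. Their geometric mean is 2.09, a share of 67.6%.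

The forecast says 70% (56% to 82%), above my middle but inside my bracket: “the share is therefore the initial rate ratio”. For 25 min it says 0.1%, with isomer of the product A ahead.

At 0.20 s the flask gives 69.1%, odds of 2.24, inside the bracket. At 25 min it gives 4.30%, with isomer of the product A ahead at 59.9% against 2.69% of target.

    target → over-reaction product (k = 0.00280 s⁻¹)
    target ⇌ isomer of the product A (K = 13.0, k = 0.00210 s⁻¹)
    starting material ⇌ other conformer (K = 3.10, k = 0.00770 s⁻¹)
    other conformer → isomer of the product A (k = 0.0240 s⁻¹)
    starting material → target (k = 0.0540 s⁻¹)
    target ⇌ isomer of the product B (K = 1.70, k = 0.00210 s⁻¹)

Take the neighbouring flask charged with 2.50 equiv of other conformer. If each feed starts in proportion to its charge, the early odds per equivalent stay as they are, and the odds in that flask are these divided by that amount. The bracket then runs from 39.7% to 51.5%, with 45.5% in the middle. The neighbouring flask gives a share of 47.3% at 0.20 s.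

The earlier runs and the new flask were computed for an exercise; noise was put on by code.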